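**Strategy.** Everything rests on cutting the C3–C4 bond of the pyranone ring C, which joins the A-ring carbonyl carbon C4 to the B-ring-bearing carbon C3. Read forwards, a carbene-catalysed crossed benzoin reaction turns C4, still an A-ring aldehyde carbon, into an acyl-anion donor toward C3, an aryl ketone carbon held in reach by the O1–C2 ether tether; one operation forms C3–C4 and closes ring C as a 3-hydroxyisoflavanone. The precursor is a bis-silylated keto-aldehyde that already carries the complete (R,Z)-dienyl chain on C3' of ring B, so only dehydration across C2–C3 and desilylation follow. The chain's stereocentre is bought with (R)-citronellal and its Z-alkene is delivered by a stereoretentive Suzuki coupling.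

Key step: step 8

Remark: isoflavone numbering is used (O1, C2, C3, C4, C4a–C8a; ring B C1'–C6'; chain C1''–C8'' outward from C3'). The ring closure does create a C3 carbinol centre, left uncontrolled because step 9 removes it. The chain is coupled before the ketone is brominated and the aryl ether is made last, so the base-sensitive keto-aldehyde 12 meets only the key step. The ee of 16 is that of the citronellal used.

**Step 1**
Reactants: 1 (R)-citronellal, (3R)-3,7-dimethyloct-6-enal
Product: 3 (3R)-3,7-dimethyloct-6-en-1-yne, via enol nonaflate 2 (not isolated)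
Conditions: NfF (1.2 equiv), phosphazene base P2-Et (2.4 equiv), DMF, −20 °C → rt
Reagents that add atoms: nonafluorobutanesulfonyl fluoride (NfF), O=S(=O)(F)C(F)(F)C(F)(F)C(F)(F)C(F)(F)F (its atoms are held only in intermediate 2; none remain in 3)
Why: One-pot enol nonaflation–elimination of an enolisable aldehyde (a known aldehyde-to-terminal-alkyne dehydration): the phosphazene base enolises only toward C2, O-sulfonylation gives 2 and base-induced E2 loss of nonaflate gives the alkyne, while the C3 centre is neither the enolised carbon nor acidic enough as a propargylic C–H to be touched, so its R configuration should be retained.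

**Step 2**
Reactants: 3 (3R)-3,7-dimethyloct-6-en-1-yne (1.2 equiv)
Product: 4 2-[(1Z,3R)-3,7-dimethylocta-1,6-dien-1-yl]-4,4,5,5-tetramethyl-1,3,2-dioxaborolane
Conditions: HBpin (1.0 equiv), [Rh(cod)Cl]2 (1.5 mol%), P(i-Pr)3 (6 mol%), Et3N, cyclohexane, rt
Reagents that add atoms: pinacolborane, CC1(C)OBOC1(C)C
Why: Rhodium-catalysed formal trans-hydroboration of a terminal alkyne, which runs through a rhodium vinylidene and places boron on C1 cis to the C3 substituent to give the (Z)-alkenylboronate; the trisubstituted C6=C7 alkene is inert to HBpin under these conditions and keeping the alkyne in slight excess guards against Z-to-E isomerisation.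

**Step 3**
Reactants: 5 3'-bromo-4'-hydroxyacetophenone
Product: 6 1-[3-bromo-4-(triisopropylsilyloxy)phenyl]ethanone
Conditions: TIPSCl, imidazole, DMF, rt
Reagents that add atoms: chlorotriisopropylsilane (TIPSCl), CC(C)[Si](Cl)(C(C)C)C(C)C
Why: Imidazole-promoted O-silylation of a phenol; TIPS is chosen because its bulk lets the aryl silyl ether survive the aqueous base of step 4, the enol silylation of step 5 and the carbonate of step 7, and the methyl ketone is untouched.

**Step 4**
Reactants: 6 1-[3-bromo-4-(triisopropylsilyloxy)phenyl]ethanone; 4 (Z)-alkenylboronate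
Product: 7 1-{3-[(1Z,3R)-3,7-dimethylocta-1,6-dien-1-yl]-4-(triisopropylsilyloxy)phenyl}ethanone
Conditions: Pd(dppf)Cl2·CH2Cl2 (5 mol%), K3PO4, THF–H2O (10:1), 60 °C
Reagents that add atoms: none
Why: Suzuki–Miyaura cross-coupling, in which oxidative addition at the aryl bromide, transmetalation of the alkenylboronate and reductive elimination all proceed with retention at the alkene, so the Z C1''=C2'' geometry and the uninvolved C3'' centre are carried into 7, while the methyl ketone and the hindered aryl TIPS ether tolerate aqueous phosphate.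

**Step 5**
Reactants: 7 1-{3-[(1Z,3R)-3,7-dimethylocta-1,6-dien-1-yl]-4-(triisopropylsilyloxy)phenyl}ethanone
Product: 9 2-bromo-1-{3-[(1Z,3R)-3,7-dimethylocta-1,6-dien-1-yl]-4-(triisopropylsilyloxy)phenyl}ethanone, via trimethylsilyl enol ether 8 (not isolated)
Conditions: TMSOTf, Et3N, CH2Cl2, 0 °C; crude 8 taken up in pentane and concentrated; then NBS (1.0 equiv), NaHCO3, THF, −78 °C, dark
Reagents that add atoms: N-bromosuccinimide, O=C1CCC(=O)N1Br; trimethylsilyl triflate, C[Si](C)(C)OS(=O)(=O)C(F)(F)F (its silyl group is held only in intermediate 8)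
Why: α-Bromination of a ketone through its silyl enol ether: soft enolisation gives 8, whose electron-rich enol double bond reacts with NBS at −78 °C far faster than the trisubstituted alkene or the Z-styrene, so one equivalent of NBS should brominate only the former methyl carbon (the future C2); the step is placed after the coupling because an α-bromoketone would not survive palladium(0) and base.

**Step 6**
Reactants: 10 2,4-dihydroxybenzaldehyde
Product: 11 2-hydroxy-4-(triisopropylsilyloxy)benzaldehyde
Conditions: TIPSCl (1.05 equiv), imidazole, CH2Cl2, 0 °C → rt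
Reagents that add atoms: chlorotriisopropylsilane (TIPSCl), CC(C)[Si](Cl)(C(C)C)C(C)C
Why: Regioselective phenol silylation: the 2-OH is locked in a hydrogen bond to the ortho aldehyde and is the more hindered one, so one equivalent of TIPSCl should react at the free 4-OH.

**Step 7**
Reactants: 9 α-bromoketone; 11 2-hydroxy-4-(triisopropylsilyloxy)benzaldehyde
Product: 12 2-(2-{3-[(1Z,3R)-3,7-dimethylocta-1,6-dien-1-yl]-4-(triisopropylsilyloxy)phenyl}-2-oxoethoxy)-4-(triisopropylsilyloxy)benzaldehyde
Conditions: K2CO3, acetone, rt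
Reagents that add atoms: none
Why: Williamson ether synthesis by SN2 displacement of the activated α-bromoketone by the phenoxide of 11, forming the O1–C2 bond; carbonate in acetone at room temperature is mild enough that 12 should not go on to the aldol (Rap–Stoermer type) benzofuran condensation, and the step is placed directly before the key step so that this base-sensitive keto-aldehyde sees no other reaction.

**Step 8**
Reactants: 12 bis-TIPS keto-aldehyde
Product: 13 3-{3-[(1Z,3R)-3,7-dimethylocta-1,6-dien-1-yl]-4-(triisopropylsilyloxy)phenyl}-3-hydroxy-7-(triisopropylsilyloxy)chroman-4-one (both C3 epimers)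
Conditions: 2-(pentafluorophenyl)-6,7-dihydro-5H-pyrrolo[2,1-c][1,2,4]triazol-2-ium tetrafluoroborate (15 mol%), Et3N (30 mol%), degassed toluene (0.05 M), rt
Reagents that add atoms: none
Why: The triazolylidene freed by the amine adds to the aldehyde carbon (future C4) and proton transfer gives the Breslow intermediate, an acyl-anion equivalent, which attacks the tethered aryl ketone carbon (future C3); proton transfer and loss of the carbene then release the α-ketol, so the C3–C4 bond and ring C arise in one catalytic operation. The closest known reaction is the carbene-catalysed intramolecular crossed aldehyde–ketone benzoin cyclisation of 2-(2-oxoalkoxy)benzaldehydes to 3-hydroxychroman-4-ones. Ring C closes in a 6-exo-trig mode, the ketone C=O lying outside the new O1–C2–C3–C4–C4a–C8a ring. The new C3 carbinol centre is not controlled by the achiral catalyst and the remote C3'' centre should exert no useful bias, so both C3 epimers are expected, which is immaterial because C3 becomes sp2 in step 9. Chemoselectivity requires the aldehyde as donor and the ketone as acceptor; this is secured because only the aldehyde has the C–H needed to form a Breslow intermediate, the six-membered intramolecular closure should outrun homo-benzoin of the hindered, electron-rich aldehyde, and a weak amine base in substoichiometric amount at room temperature keeps the enolisable O–CH2–C(=O) unit from the competing aldol route to a 2-aroylbenzofuran. These near-neutral conditions should also leave the Z-styrene, the trisubstituted alkene, the C3'' centre and both aryl silyl ethers untouched.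

**Step 9**
Reactants: 13 3-hydroxyisoflavanone (epimer mixture)
Product: 15 3-{3-[(1Z,3R)-3,7-dimethylocta-1,6-dien-1-yl]-4-(triisopropylsilyloxy)phenyl}-7-(triisopropylsilyloxy)-4H-chromen-4-one, via C3 sulfamate ester 14 (not isolated)
Conditions: Burgess reagent (2 equiv), THF, rt → 50 °C
Reagents that add atoms: Burgess reagent, methyl N-(triethylammoniosulfonyl)carbamate, CC[N+](CC)(CC)S(=O)(=O)[N-]C(=O)OC (its atoms are held only in intermediate 14)
Why: Burgess dehydration: the tertiary C3–OH is converted into the sulfamate 14, which undergoes thermal syn-elimination; C2 is the only neighbouring carbon that bears hydrogen and each C3 epimer has a syn C2–H, so both should converge on the C2=C3 bond of the chromen-4-one under neutral conditions that spare the alkenes and silyl ethers.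

**Step 10**
Reactants: 15 bis-TIPS isoflavone
Product: 16 7-hydroxy-3-{4-hydroxy-3-[(1Z,3R)-3,7-dimethylocta-1,6-dien-1-yl]phenyl}-4H-chromen-4-one (CNP0200226.1)
Conditions: TBAF (2.5 equiv), AcOH (2.5 equiv), THF, 0 °C → rt
Reagents that add atoms: none
Why: Fluoride-induced cleavage of both aryl Si–O bonds (desilylation), buffered with acetic acid so that the phenoxides are protonated at once and the base-sensitive pyranone ring is not opened; the Z-alkene, the trisubstituted alkene and C3'' are not affected, so 16 should be obtained as the single (R,Z) isomer.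

**Compound list**

1 | (R)-citronellal, (3R)-3,7-dimethyloct-6-enal | CC(C)=CCC[C@@H](C)CC=O | starting material
2 | (3R)-3,7-dimethylocta-1,6-dien-1-yl nonafluorobutane-1-sulfonate (E/Z mixture at C1=C2) | CC(C)=CCC[C@@H](C)C=COS(=O)(=O)C(F)(F)C(F)(F)C(F)(F)C(F)(F)F | intermediate (not isolated)
3 | (3R)-3,7-dimethyloct-6-en-1-yne | CC(C)=CCC[C@@H](C)C#C | intermediate
4 | 2-[(1Z,3R)-3,7-dimethylocta-1,6-dien-1-yl]-4,4,5,5-tetramethyl-1,3,2-dioxaborolane | CC(C)=CCC[C@@H](C)/C=C\B1OC(C)(C)C(C)(C)O1 | intermediate
5 | 3'-bromo-4'-hydroxyacetophenone | CC(=O)c1ccc(O)c(Br)c1 | starting material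
6 | 1-[3-bromo-4-(triisopropylsilyloxy)phenyl]ethanone | CC(=O)c1ccc(O[Si](C(C)C)(C(C)C)C(C)C)c(Br)c1 | intermediate
7 | 1-{3-[(1Z,3R)-3,7-dimethylocta-1,6-dien-1-yl]-4-(triisopropylsilyloxy)phenyl}ethanone | CC(C)=CCC[C@@H](C)/C=C\c1cc(C(C)=O)ccc1O[Si](C(C)C)(C(C)C)C(C)C | intermediate
8 | {1-[3-((1Z,3R)-3,7-dimethylocta-1,6-dien-1-yl)-4-(triisopropylsilyloxy)phenyl]ethenyloxy}trimethylsilane | CC(C)=CCC[C@@H](C)/C=C\c1cc(C(=C)O[Si](C)(C)C)ccc1O[Si](C(C)C)(C(C)C)C(C)C | intermediate (not isolated)
9 | 2-bromo-1-{3-[(1Z,3R)-3,7-dimethylocta-1,6-dien-1-yl]-4-(triisopropylsilyloxy)phenyl}ethanone | CC(C)=CCC[C@@H](C)/C=C\c1cc(C(=O)CBr)ccc1O[Si](C(C)C)(C(C)C)C(C)C | intermediate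
10 | 2,4-dihydroxybenzaldehyde | O=Cc1ccc(O)cc1O | starting material
11 | 2-hydroxy-4-(triisopropylsilyloxy)benzaldehyde | O=Cc1ccc(O[Si](C(C)C)(C(C)C)C(C)C)cc1O | intermediate
12 | 2-(2-{3-[(1Z,3R)-3,7-dimethylocta-1,6-dien-1-yl]-4-(triisopropylsilyloxy)phenyl}-2-oxoethoxy)-4-(triisopropylsilyloxy)benzaldehyde | CC(C)=CCC[C@@H](C)/C=C\c1cc(C(=O)COc2cc(O[Si](C(C)C)(C(C)C)C(C)C)ccc2C=O)ccc1O[Si](C(C)C)(C(C)C)C(C)C | intermediate
13 | 3-{3-[(1Z,3R)-3,7-dimethylocta-1,6-dien-1-yl]-4-(triisopropylsilyloxy)phenyl}-3-hydroxy-7-(triisopropylsilyloxy)chroman-4-one (both C3 epimers) | CC(C)=CCC[C@@H](C)/C=C\c1cc(C2(O)COc3cc(O[Si](C(C)C)(C(C)C)C(C)C)ccc3C2=O)ccc1O[Si](C(C)C)(C(C)C)C(C)C | intermediate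
14 | triethylammonium salt of the C3 O-[N-(methoxycarbonyl)sulfamate] of 13 | CC(C)=CCC[C@@H](C)/C=C\c1cc(C2(OS(=O)(=O)[N-]C(=O)OC)COc3cc(O[Si](C(C)C)(C(C)C)C(C)C)ccc3C2=O)ccc1O[Si](C(C)C)(C(C)C)C(C)C.CC[NH+](CC)CC | intermediate (not isolated)
15 | 3-{3-[(1Z,3R)-3,7-dimethylocta-1,6-dien-1-yl]-4-(triisopropylsilyloxy)phenyl}-7-(triisopropylsilyloxy)-4H-chromen-4-one | CC(C)=CCC[C@@H](C)/C=C\c1cc(-c2coc3cc(O[Si](C(C)C)(C(C)C)C(C)C)ccc3c2=O)ccc1O[Si](C(C)C)(C(C)C)C(C)C | intermediate
16 | 7-hydroxy-3-{4-hydroxy-3-[(1Z,3R)-3,7-dimethylocta-1,6-dien-1-yl]phenyl}-4H-chromen-4-one | CC(C)=CCC[C@@H](C)/C=C\c1cc(-c2coc3cc(O)ccc3c2=O)ccc1O | target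

**Step count.** Total: 10 steps. Longest linear sequence: 8 steps (steps 1, 2, 4, 5, 7, 8, 9, 10).

**Steps most likely to fail**

1. Step 8. The amine may enolise the O–CH2–C(=O) unit so that intramolecular aldol condensation onto the aldehyde and aromatisation to a benzofuran compete, or carbene addition to the electron-rich aldehyde may be so slow that conversion stalls. Fallback: build ring C by the classical deoxybenzoin route and attach the chain last. It sets out from 4 and returns at 15.
   - Resorcinol and (3-bromo-4-hydroxyphenyl)acetic acid are joined by BF3·OEt2-mediated Friedel–Crafts acylation to 2-(3-bromo-4-hydroxyphenyl)-1-(2,4-dihydroxyphenyl)ethanone F1.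
   - Vilsmeier-type formylation–cyclisation (BF3·OEt2, DMF, MsCl, 70 °C) closes the pyranone to 3-(3-bromo-4-hydroxyphenyl)-7-hydroxy-4H-chromen-4-one F2.
   - TIPSCl and imidazole give 3-[3-bromo-4-(triisopropylsilyloxy)phenyl]-7-(triisopropylsilyloxy)-4H-chromen-4-one F3.
   - Suzuki–Miyaura coupling of F3 with 4 under the step 4 conditions should give 15, from which step 10 follows.

2. Step 5. Chemoselectivity of the electrophilic bromination may be lost (attack on the trisubstituted alkene or the electron-rich styrene), or the silyl enol ether may hydrolyse before it is brominated. Fallback: brominate before any alkene is present and couple last. It sets out from 6 and returns at 12.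
   - Phenyltrimethylammonium tribromide in THF at rt should give 2-bromo-1-[3-bromo-4-(triisopropylsilyloxy)phenyl]ethanone F4.
   - Alkylation of 11 with F4 (K2CO3, acetone, rt) gives 2-{2-[3-bromo-4-(triisopropylsilyloxy)phenyl]-2-oxoethoxy}-4-(triisopropylsilyloxy)benzaldehyde F5.
   - Suzuki–Miyaura coupling of F5 with 4 under weakly basic conditions (Pd(OAc)2, SPhos, powdered K3PO4, THF, rt to 40 °C) should give 12. The mild base is chosen to hold back the aldol condensation of the keto-aldehyde.

3. Step 2. Z selectivity may erode through rhodium hydride-mediated isomerisation of the alkenylboronate, or conversion of the α-branched alkyne may be incomplete. Fallback: set the Z geometry by syn semihydrogenation of an aryl alkyne instead. It sets out from 3 and 6 and returns at 7, so steps 2 and 4 are no longer needed.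
   - Sonogashira coupling of 3 with 6 (Pd(PPh3)2Cl2, CuI, Et3N, 60 °C) gives 1-{3-[(3R)-3,7-dimethyloct-6-en-1-yn-1-yl]-4-(triisopropylsilyloxy)phenyl}ethanone F6.
   - Lindlar hydrogenation of F6 (Pd/CaCO3–Pb, quinoline, H2, EtOAc, rt) should add hydrogen syn to the alkyne only and give 7.

**Further compounds**

F1 | step 8 | 2-(3-bromo-4-hydroxyphenyl)-1-(2,4-dihydroxyphenyl)ethanone | O=C(Cc1ccc(O)c(Br)c1)c1ccc(O)cc1O
F2 | step 8 | 3-(3-bromo-4-hydroxyphenyl)-7-hydroxy-4H-chromen-4-one | O=c1c(-c2ccc(O)c(Br)c2)coc2cc(O)ccc12
F3 | step 8 | 3-[3-bromo-4-(triisopropylsilyloxy)phenyl]-7-(triisopropylsilyloxy)-4H-chromen-4-one | O=c1c(-c2ccc(O[Si](C(C)C)(C(C)C)C(C)C)c(Br)c2)coc2cc(O[Si](C(C)C)(C(C)C)C(C)C)ccc12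
F4 | step 5 | 2-bromo-1-[3-bromo-4-(triisopropylsilyloxy)phenyl]ethanone | O=C(CBr)c1ccc(O[Si](C(C)C)(C(C)C)C(C)C)c(Br)c1
F5 | step 5 | 2-{2-[3-bromo-4-(triisopropylsilyloxy)phenyl]-2-oxoethoxy}-4-(triisopropylsilyloxy)benzaldehyde | O=Cc1ccc(O[Si](C(C)C)(C(C)C)C(C)C)cc1OCC(=O)c1ccc(O[Si](C(C)C)(C(C)C)C(C)C)c(Br)c1
F6 | step 2 | 1-{3-[(3R)-3,7-dimethyloct-6-en-1-yn-1-yl]-4-(triisopropylsilyloxy)phenyl}ethanone | CC(C)=CCC[C@@H](C)C#Cc1cc(C(C)=O)ccc1O[Si](C(C)C)(C(C)C)C(C)C
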